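The runs are simulated with made-up constants; noise was put on by code.

| flask | G | Z | time |
|---|---|---|---|
| south | 100 mM | 300 mM |  |
| west | 50.0 mM | 250 mM |  |
| north-east | 150 mM | 300 mM |  |
| north-west | 300 mM | 300 mM | 75 min |

| run | time / min | [L] / mM |
|---|---|---|
| south run | 3.0 | 1.0 |
| south run | 5.1 | 2.2 |
| south run | 8.8 | 5.3 |
| south run | 15 | 9.6 |
| south run | 26 | 15.1 |
| south run | 44 | 20.9 |
| south run | 75 | 23.8 |
| west run | 3.0 | 0.8 |
| west run | 5.1 | 1.5 |
| west run | 8.8 | 3.1 |
| west run | 15 | 5.2 |
| west run | 26 | 8.6 |
| west run | 44 | 10.8 |
| west run | 75 | 11.9 |
| north-east run | 3.0 | 1.2 |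
| north-east run | 5.1 | 3.6 |
| north-east run | 8.8 | 6.4 |
| north-east run | 15 | 12.8 |
| north-east run | 26 | 19.7 |
| north-east run | 44 | 28.0 |
| north-east run | 75 | 34.0 |

(readings scatter by 0.3 mM)

- Overall: G + Z -> L.
- Constant volume, constant temperature.
- Readings of a species count what is bound in complexes too.
- "The second partner" is Z.
- An order is taken over about fifteen percent of the charge, up and down.

1. reaction order in [Z] at the outset, round the charge of the south run, defined at two percent of the G turned into L
2. reaction order in [G] at the outset, round the charge of the south run, defined at two percent of the G turned into L (one fixed amount of L, the same in the runs compared)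
3. L in the north-west run at 75 min, as a share of the G charged

Start from the leftover. At 75 min the south run holds 23.8 mM of L from 100 mM of G, so 76.2 mM of that G is not in L. G is the limiting reagent there, charged at less than the 300 mM of Z. Yet the south curve flattens near a quarter of the G charged.

Two chemists argue over north-west. The first holds that the share is constant: L at the last reading grows in step with G. West and south both read 23.8%, so she expects 71.4 mM of L in north-west, again 23.8%.

The second made the forecast, and she points to north-east. It has the Z of south but reads 22.7%, lower than south. The forecast gives an order in G of 0.8, an order in Z of 0.3, and 20% for north-west, since “the share should slip slightly with more G”.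

My own reckoning needs one quantity. Call it the yield exponent 0.880: the power of the G charge that L at 75 min follows at fixed Z, as read from south and north-east. An exponent of one means a constant share. Carried from north-east to north-west, the reading gives 62.6 mM of L, or 20.9%. That is a little above the forecast's figure.

The simulation gives 0.52 for the order in G and 0.51 for the order in Z, both outside the forecast's margins. Its 18.5% for north-west lies within the forecast's margin.

    G → Q (0.06840 min⁻¹)
    Q + Z → L (0.3966 M⁻¹ min⁻¹)
    Q → J (0.1590 min⁻¹)
    2 Z → Lx (0.07440 M⁻¹ min⁻¹)
    2 G ⇌ G2, settled at all times (17.60 M⁻¹)

North-west holds 55.4 mM of L, less than my reckoning. At the outset, round the south charge, the order in G is 0.52, lower than the yield exponent. From north-east to north-west the exponent reads 0.705, lower than 0.880. Taken from south down to west, 0.880 gives 12.9 mM, more than the 11.9 mM read there, with west at 250 mM of Z.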